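## Retrosynthetic overview

1. Target 12 is 3-O-galloyl-(−)-epicatechin-(4β→8)-3-O-galloyl-(−)-epicatechin-(4β→8)-(+)-catechin; it comes from trimer 11 by one global hydrogenolysis of 18 benzyl ethers.
2. Both interflavan C4–C8 bonds are cut as "C4 benzylic nucleophile + C8 aryl bromide". A C4 acetate is turned in the flask into a nickel-bound C4 radical, the reverse of the usual C4 quinone-methide cation, so two carbon electrophiles (C4–OAc, C8–Br) are joined under reduction and the bromine fixes the 4→8 regiochemistry.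
3. One donor 5 (three steps from (−)-epicatechin) is used twice: with bromide 8 from (+)-catechin to give dimer 9, then, after C8 bromination of 9 to 10, again to give 11.
4. No ring is formed. The three pyran rings C and six of the eight stereocentres come from the two natural flavan-3-ols; the two C4 centres are set in the couplings (aryl delivered anti to the 3-O-gallate, 4β).

Assumption: common reagents (BnBr, AcOH, NBS, DDQ, DCC) are bought and not numbered; numbers are given to the skeleton-carrying starting materials, the intermediates and the target.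

## Route

Step 1
Reactants: 1 (−)-epicatechin
Product: 2 tetra-O-benzyl-(−)-epicatechin (5,7,3′,4′-tetra-O-benzyl; 3-OH free; 2R,3R)
Conditions: BnBr (4.4 equiv), K2CO3, DMF, 0 °C → rt
Reagents that add atoms: benzyl bromide, BrCc1ccccc1
Why: Williamson ether synthesis; K2CO3 deprotonates only the four phenols, so the secondary 3-OH stays free and no stereocentre is touched.

Step 2
Reactants: 2 tetra-O-benzyl-(−)-epicatechin
Product: 3 4β-acetoxy-5,7,3′,4′-tetra-O-benzyl-(−)-epicatechin (2,3-cis, 3,4-trans; 3-OH free)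
Conditions: DDQ (1.5 equiv), AcOH (10 equiv), 4 Å MS, CH2Cl2, 0 °C → rt
Reagents that add atoms: acetic acid, CC(=O)O
Why: DDQ benzylic oxidation (hydride abstraction at C4 gives the ring-A-stabilised quinone-methide cation), which acetic acid traps anti to the 3-OH (4β); this C4 configuration is not needed later because C4 becomes planar in the coupling.

Step 3
Reactants: 3 4β-acetoxy-5,7,3′,4′-tetra-O-benzyl-(−)-epicatechin; 4 3,4,5-tris(benzyloxy)benzoic acid
Product: 5 4β-acetoxy-5,7,3′,4′-tetra-O-benzyl-3-O-[3,4,5-tris(benzyloxy)benzoyl]-(−)-epicatechin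
Conditions: 4 (1.5 equiv), DCC, DMAP, CH2Cl2, rt
Reagents that add atoms: none
Why: Steglich esterification of the only free hydroxyl; acylation at oxygen leaves C3 (S) unchanged and the trans-diaxial 4-acetate cannot migrate.

Step 4
Reactants: 6 (+)-catechin
Product: 7 tetra-O-benzyl-(+)-catechin (5,7,3′,4′-tetra-O-benzyl; 3-OH free; 2R,3S)
Conditions: BnBr (4.4 equiv), K2CO3, DMF, 0 °C → rt
Reagents that add atoms: benzyl bromide, BrCc1ccccc1
Why: Williamson ether synthesis selective for the phenols, as in step 1; the free 3-OH is the one that is free in the target.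

Step 5
Reactants: 7 tetra-O-benzyl-(+)-catechin
Product: 8 8-bromo-5,7,3′,4′-tetra-O-benzyl-(+)-catechin
Conditions: NBS (1.0 equiv), CH2Cl2, −78 °C → rt
Reagents that add atoms: N-bromosuccinimide, O=C1CCC(=O)N1Br
Why: electrophilic aromatic bromination; C8 of ring A (between O1 and the 7-benzyloxy group) is more reactive and less hindered than C6, which is flanked by two benzyloxy groups.

Step 6
Reactants: 5 4β-acetoxy-5,7,3′,4′-tetra-O-benzyl-3-O-[3,4,5-tris(benzyloxy)benzoyl]-(−)-epicatechin; 8 8-bromo-5,7,3′,4′-tetra-O-benzyl-(+)-catechin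
Product: 9 protected dimer, [5,7,3′,4′-tetra-O-benzyl-3-O-(3,4,5-tris(benzyloxy)benzoyl)-(−)-epicatechin]-(4β→8)-[5,7,3′,4′-tetra-O-benzyl-(+)-catechin]
Conditions: 5 (1.5 equiv), NiBr2(dme) (10 mol %), 4,4′-di-tert-butyl-2,2′-bipyridine (15 mol %), Mn powder (3 equiv), NaI (0.5 equiv), DMA, 40 °C
Reagents that add atoms: none
Why: Proposed new method: nickel-catalysed reductive cross-electrophile coupling of a secondary benzylic acetate with a hindered, electron-rich aryl bromide; zerovalent nickel inserts into the C8–Br bond of 8, the doubly oxygen-activated benzylic acetate of 5 (partly exchanged to the iodide by NaI) is reduced by low-valent nickel to the C4 benzylic radical, and this C4 nucleophile (a radical, so the 3-O-gallate is not lost by β-elimination as it would be from a carbanion) is captured by the aryl-nickel species, after which the trivalent nickel intermediate reductively eliminates on the β face, anti to the 3α-gallate and the 2α-aryl group, giving 4β (3,4-trans) whatever the configuration of the acetate; closest known reaction type: Ni/bipyridine/Mn or Zn cross-electrophile couplings of benzylic esters and chlorides with aryl halides, and trans-selective nickel arylation of 2-substituted cyclic radicals.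

Step 7
Reactants: 9 protected dimer
Product: 10 bromo dimer, as 9 with bromine at C8 of the epicatechin-gallate unit
Conditions: NBS (1.0 equiv), CH2Cl2, −78 → −20 °C
Reagents that add atoms: N-bromosuccinimide, O=C1CCC(=O)N1Br
Why: electrophilic aromatic bromination; the only free C8 in 9 (on the epicatechin unit) is the most reactive and least hindered position, the same site attacked in cationic chain extension of such dimers, while both C6 positions lie between two benzyloxy groups.

Step 8
Reactants: 5 4β-acetoxy-5,7,3′,4′-tetra-O-benzyl-3-O-[3,4,5-tris(benzyloxy)benzoyl]-(−)-epicatechin; 10 bromo dimer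
Product: 11 protected trimer, octadeca-O-benzyl derivative of the target
Conditions: 5 (2 equiv), NiBr2(dme) (15 mol %), 4,4′-di-tert-butyl-2,2′-bipyridine (20 mol %), Mn powder (3 equiv), NaI (0.5 equiv), DMA, 40 °C
Reagents that add atoms: none
Why: Proposed new method: the same nickel-catalysed reductive cross-electrophile coupling as in step 6 (aryl-nickel from the C8–Br bond of 10 captures the C4 radical from 5 and reductive elimination from trivalent nickel occurs anti to the 3α-gallate, setting the second C4 as 4β); closest known reaction type: Ni/bipyridine/Mn cross-electrophile coupling of benzylic esters with aryl bromides.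

Step 9
Reactants: 11 protected trimer
Product: 12 3-O-galloyl-(−)-epicatechin-(4β→8)-3-O-galloyl-(−)-epicatechin-(4β→8)-(+)-catechin (target)
Conditions: H2 (1 atm), Pd(OH)2/C, THF/MeOH/H2O (20:1:1), rt
Reagents that add atoms: none
Why: catalytic hydrogenolysis of 18 benzyl ethers under neutral conditions; the two gallate esters, the acid-labile interflavan bonds and all eight stereocentres are untouched.

## Compound list

1 | (−)-epicatechin | O[C@@H]1Cc2c(O)cc(O)cc2O[C@@H]1c1ccc(O)c(O)c1 | starting material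
2 | 5,7,3′,4′-tetra-O-benzyl-(−)-epicatechin | O[C@@H]1Cc2c(OCc9ccccc9)cc(OCc9ccccc9)cc2O[C@@H]1c1ccc(OCc9ccccc9)c(OCc9ccccc9)c1 | intermediate
3 | 4β-acetoxy-5,7,3′,4′-tetra-O-benzyl-(−)-epicatechin | CC(=O)O[C@H]1c2c(OCc9ccccc9)cc(OCc9ccccc9)cc2O[C@H](c2ccc(OCc9ccccc9)c(OCc9ccccc9)c2)[C@@H]1O | intermediate
4 | 3,4,5-tris(benzyloxy)benzoic acid | OC(=O)c1cc(OCc2ccccc2)c(OCc2ccccc2)c(OCc2ccccc2)c1 | starting material
5 | 4β-acetoxy-5,7,3′,4′-tetra-O-benzyl-3-O-[3,4,5-tris(benzyloxy)benzoyl]-(−)-epicatechin | CC(=O)O[C@H]1c2c(OCc9ccccc9)cc(OCc9ccccc9)cc2O[C@H](c2ccc(OCc9ccccc9)c(OCc9ccccc9)c2)[C@@H]1OC(=O)c1cc(OCc9ccccc9)c(OCc9ccccc9)c(OCc9ccccc9)c1 | intermediate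
6 | (+)-catechin | O[C@H]1Cc2c(O)cc(O)cc2O[C@@H]1c1ccc(O)c(O)c1 | starting material
7 | 5,7,3′,4′-tetra-O-benzyl-(+)-catechin | c1c(OCc9ccccc9)cc(OCc9ccccc9)c2c1O[C@H](c1ccc(OCc9ccccc9)c(OCc9ccccc9)c1)[C@@H](O)C2 | intermediate
8 | 8-bromo-5,7,3′,4′-tetra-O-benzyl-(+)-catechin | Brc1c(OCc9ccccc9)cc(OCc9ccccc9)c2c1O[C@H](c1ccc(OCc9ccccc9)c(OCc9ccccc9)c1)[C@@H](O)C2 | intermediate
9 | protected dimer, [tetra-O-benzyl-3-O-(tri-O-benzylgalloyl)-(−)-epicatechin]-(4β→8)-[tetra-O-benzyl-(+)-catechin] | O=C(O[C@@H]1[C@@H](c2c(OCc9ccccc9)cc(OCc9ccccc9)c3c2O[C@H](c2ccc(OCc9ccccc9)c(OCc9ccccc9)c2)[C@@H](O)C3)c2c(OCc9ccccc9)cc(OCc9ccccc9)cc2O[C@@H]1c1ccc(OCc9ccccc9)c(OCc9ccccc9)c1)c1cc(OCc9ccccc9)c(OCc9ccccc9)c(OCc9ccccc9)c1 | intermediate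
10 | bromo dimer, 9 with Br at C8 of the epicatechin-gallate unit | O=C(O[C@@H]1[C@@H](c2c(OCc9ccccc9)cc(OCc9ccccc9)c3c2O[C@H](c2ccc(OCc9ccccc9)c(OCc9ccccc9)c2)[C@@H](O)C3)c2c(OCc9ccccc9)cc(OCc9ccccc9)c(Br)c2O[C@@H]1c1ccc(OCc9ccccc9)c(OCc9ccccc9)c1)c1cc(OCc9ccccc9)c(OCc9ccccc9)c(OCc9ccccc9)c1 | intermediate
11 | protected trimer, octadeca-O-benzyl derivative of 12 | O=C(O[C@@H]1[C@@H](c2c(OCc9ccccc9)cc(OCc9ccccc9)c3c2O[C@H](c2ccc(OCc9ccccc9)c(OCc9ccccc9)c2)[C@@H](O)C3)c2c(OCc9ccccc9)cc(OCc9ccccc9)c([C@H]3c4c(OCc9ccccc9)cc(OCc9ccccc9)cc4O[C@H](c4ccc(OCc9ccccc9)c(OCc9ccccc9)c4)[C@@H]3OC(=O)c3cc(OCc9ccccc9)c(OCc9ccccc9)c(OCc9ccccc9)c3)c2O[C@@H]1c1ccc(OCc9ccccc9)c(OCc9ccccc9)c1)c1cc(OCc9ccccc9)c(OCc9ccccc9)c(OCc9ccccc9)c1 | intermediate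
12 | 3-O-galloyl-(−)-epicatechin-(4β→8)-3-O-galloyl-(−)-epicatechin-(4β→8)-(+)-catechin (CNP0269915.2) | O=C(O[C@@H]1[C@@H](c2c(O)cc(O)c3c2O[C@H](c2ccc(O)c(O)c2)[C@@H](O)C3)c2c(O)cc(O)c([C@H]3c4c(O)cc(O)cc4O[C@H](c4ccc(O)c(O)c4)[C@@H]3OC(=O)c3cc(O)c(O)c(O)c3)c2O[C@@H]1c1ccc(O)c(O)c1)c1cc(O)c(O)c(O)c1 | target

## Step count and risks

Total step count: 9. Longest linear sequence: 7 steps (steps 1, 2, 3, 6, 7, 8, 9, from (−)-epicatechin).

The three steps most likely to fail:

**Step 6 (first nickel coupling).** The aryl bromide has two ortho oxygen substituents and the benzylic radical is crowded, so homocoupling, reduction at C4 or loss of the gallate to a flav-3-ene may win. The fallback gives up the reductive coupling and forms the bond by cationic Friedel–Crafts alkylation. It sets out from 5 and from the unbrominated nucleophile 7 (3–4 equiv). TMSOTf (0.2 equiv) in CH2Cl2 at −78 °C ionises the 4-acetate, and C8 of 7 attacks the cation anti to the 3-O-gallate. This comes back to the route at 9. It makes no new compound (F0).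

**Step 7 (bromination of the dimer).** NBS may also attack one of the two C6 positions of 9. The fallback puts the bromine on at the monomer stage, where C8 selectivity is secure. It sets out from 5: NBS in CH2Cl2 at −78 °C gives 4β-acetoxy-8-bromo-5,7,3′,4′-tetra-O-benzyl-3-O-[3,4,5-tris(benzyloxy)benzoyl]-(−)-epicatechin F1. Because its own C8 is capped, F1 cannot self-condense; with TMSOTf (0.2 equiv) in CH2Cl2 at −78 °C it alkylates C8 of 7 (3 equiv) in a cationic Friedel–Crafts reaction. This comes back to the route at 10 and bypasses 9.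

**Step 8 (second nickel coupling).** This is the same risk as step 6 with a larger bromide. The fallback sets out from 9 (2 equiv, unbrominated) and 5. TMSOTf (0.2 equiv) in CH2Cl2 at −78 °C gives cationic chain extension at the free C8 of the epicatechin unit of 9, anti to the gallate (4β). This comes back to the route at 11. It makes no new compound (F0).

## Further compounds

F0 | step 6 | none | none
F1 | step 7 | 4β-acetoxy-8-bromo-5,7,3′,4′-tetra-O-benzyl-3-O-[3,4,5-tris(benzyloxy)benzoyl]-(−)-epicatechin | CC(=O)O[C@H]1c2c(OCc9ccccc9)cc(OCc9ccccc9)c(Br)c2O[C@H](c2ccc(OCc9ccccc9)c(OCc9ccccc9)c2)[C@@H]1OC(=O)c1cc(OCc9ccccc9)c(OCc9ccccc9)c(OCc9ccccc9)c1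
F0 | step 8 | none | none
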